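## Retrosynthetic overview

- The target comes from its tris-TBS ether. That ether comes from a 1,4-diol by closing one oxolane C–O bond, and the diol comes from a trans,anti α-[aryl(hydroxy)methyl]-β-benzyl-γ-butyrolactone by hydride reduction.
- Enabling feature: oxolane C-3, which carries the carbinol, lies between C-2 (a CH2 bound to the ring oxygen) and C-4 (the benzyl-bearing stereocentre). Raising C-2 to a lactone C=O and C-3/C-4 to a C=C turns the saturated ring into a flat, achiral butenolide ring. Its C-3 becomes an enolate carbon as soon as hydride reaches C-4.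
- Key disconnection: the bond from ring C-3 to the CH(OH)Ar carbon. It is made by an asymmetric reductive aldol union of the β-benzylbutenolide with O-TBS-vanillin, which sets all three stereocentres in one operation.
- The butenolide comes from a Negishi coupling of a benzylzinc chloride with 4-bromofuran-2(5H)-one. Both arene units come from vanillin through one common silyl ether.
- Ring order: the two benzene rings and the five-membered lactone ring are bought. The lactone ring is opened by reduction and the oxolane ring is closed last, by cyclodehydration.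

Key step: step 5

Assumption: the catalyst enantiomer is taken to be the one that delivers 9; a test reduction of the butenolide shows the sense of induction.

TBS = tert-butyldimethylsilyl. Phebox = 2,6-bis(4-isopropyl-4,5-dihydrooxazol-2-yl)phenyl.

## Route

Step 1
Reactants: 1 vanillin (4-hydroxy-3-methoxybenzaldehyde)
Product: 2 4-[(tert-butyldimethylsilyl)oxy]-3-methoxybenzaldehyde
Conditions: TBSCl, imidazole, DMF, rt
Reagents that add atoms: tert-butyldimethylsilyl chloride, CC(C)(C)[Si](C)(C)Cl
Why: Imidazole-promoted O-silylation masks the acidic phenol for the organozinc, hydride and enolate chemistry ahead, and no stereocentre is formed.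

Step 2
Reactants: 2 4-[(tert-butyldimethylsilyl)oxy]-3-methoxybenzaldehyde
Product: 3 {4-[(tert-butyldimethylsilyl)oxy]-3-methoxyphenyl}methanol
Conditions: NaBH4, MeOH, 0 °C
Reagents that add atoms: none
Why: Borohydride 1,2-reduction of the aldehyde proceeds at a temperature at which the aryl silyl ether is inert.

Step 3
Reactants: 3 {4-[(tert-butyldimethylsilyl)oxy]-3-methoxyphenyl}methanol
Product: 4 tert-butyl[4-(chloromethyl)-2-methoxyphenoxy]dimethylsilane
Conditions: SOCl2, pyridine, CH2Cl2, 0 °C; used without storage
Reagents that add atoms: thionyl chloride, O=S(Cl)Cl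
Why: Deoxychlorination through the chlorosulfite (SN2 in the presence of pyridine) is fast for an electron-rich benzylic alcohol, and the base keeps the medium from attacking the silyl ether.

Step 4
Reactants: 4 tert-butyl[4-(chloromethyl)-2-methoxyphenoxy]dimethylsilane; 5 4-bromofuran-2(5H)-one
Product: 7 4-{4-[(tert-butyldimethylsilyl)oxy]-3-methoxybenzyl}furan-2(5H)-one, via benzylzinc chloride 6 (not isolated)
Conditions: Zn dust, LiCl, THF, 25 °C; then 5, Pd(PPh3)4 (3 mol %), THF, 25–50 °C
Reagents that add atoms: none
Why: LiCl-assisted zinc insertion into the benzylic C–Cl bond is followed by Negishi cross-coupling, in which the vinylogous acyl bromide adds readily to zerovalent palladium and the mild organozinc leaves the lactone and silyl ether untouched.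

Step 5
Reactants: 7 4-{4-[(tert-butyldimethylsilyl)oxy]-3-methoxybenzyl}furan-2(5H)-one; 2 4-[(tert-butyldimethylsilyl)oxy]-3-methoxybenzaldehyde
Product: 9 (3S,4R)-4-{4-[(tert-butyldimethylsilyl)oxy]-3-methoxybenzyl}-3-[(R)-{4-[(tert-butyldimethylsilyl)oxy]-3-methoxyphenyl}(hydroxy)methyl]dihydrofuran-2(3H)-one, via diethoxymethylsilyl ether 8 (not isolated)
Conditions: [iPr-Phebox]Rh(OAc)2(H2O) (2–5 mol %, the enantiomer that leads to the 4R series), 2 (1.5 equiv), (EtO)2MeSiH (2 equiv, slow addition), toluene, 50 °C; then AcOH/THF/H2O, rt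
Reagents that add atoms: none
Why: Proposed new method: the silane converts the trivalent rhodium acetate complex into a Rh–H species that transfers hydride to C-4 of butenolide 7, the rhodium enolate so formed (held as the E(O)-enolate by the five-membered ring) binds aldehyde 2 and forms the bond from C-3 to the aldehyde carbon through a Zimmerman–Traxler chair, and Si–H/Rh–O exchange releases silyl ether 8 and returns Rh–H. The closest known reaction types are the [Phebox]Rh(OAc)2(H2O)-catalysed anti-selective asymmetric reductive aldol reaction of acrylates and cyclic enones with aromatic aldehydes and the asymmetric conjugate hydrosilylation of β,β-disubstituted enoates with the same complexes, and the new element is their merger on a β-substituted butenolide. No ring is closed in this step, the lactone ring being carried through intact. C-4 (R) is set by the ligand, which exposes the Si face of C-4 to the hydride; C-3 (S) is set by the freshly placed benzyl group, which leaves open only the face that took up the hydride, the face on which rhodium already sits, so that substrate and catalyst control should reinforce each other and give the 3,4-trans ring; the carbinol carbon (R) is set by the chair with the aryl group equatorial, which translates the E(O)-geometry into the anti aldol. The step needs 1,4-hydride transfer to beat hydrosilylation of the aldehyde, which is secured by the preference of this catalyst family for conjugated C=C bonds and by the electron-rich, sluggish carbonyl group of 2, and it needs aldol capture to beat silylation of the enolate, which is secured by an excess of 2 and slow addition of the silane.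

Step 6
Reactants: 9 (3S,4R)-4-{4-[(tert-butyldimethylsilyl)oxy]-3-methoxybenzyl}-3-[(R)-{4-[(tert-butyldimethylsilyl)oxy]-3-methoxyphenyl}(hydroxy)methyl]dihydrofuran-2(3H)-one
Product: 10 (3S,4R)-4-{4-[(tert-butyldimethylsilyl)oxy]-3-methoxybenzyl}-3-[(R)-[(tert-butyldimethylsilyl)oxy]{4-[(tert-butyldimethylsilyl)oxy]-3-methoxyphenyl}methyl]dihydrofuran-2(3H)-one
Conditions: TBSOTf, 2,6-lutidine, CH2Cl2, 0 °C
Reagents that add atoms: tert-butyldimethylsilyl trifluoromethanesulfonate, CC(C)(C)[Si](C)(C)OS(=O)(=O)C(F)(F)F
Why: Silyl triflate silylation under a hindered, non-nucleophilic base avoids retro-aldol cleavage and C-3 epimerisation and removes the benzylic oxygen from competition in the later ring closure.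

Step 7
Reactants: 10 (3S,4R)-4-{4-[(tert-butyldimethylsilyl)oxy]-3-methoxybenzyl}-3-[(R)-[(tert-butyldimethylsilyl)oxy]{4-[(tert-butyldimethylsilyl)oxy]-3-methoxyphenyl}methyl]dihydrofuran-2(3H)-one
Product: 11 (2R,3R)-2-[(R)-[(tert-butyldimethylsilyl)oxy]{4-[(tert-butyldimethylsilyl)oxy]-3-methoxyphenyl}methyl]-3-{4-[(tert-butyldimethylsilyl)oxy]-3-methoxybenzyl}butane-1,4-diol
Conditions: i-Bu2AlH (5 equiv), CH2Cl2, −78 to 0 °C; aq potassium sodium tartrate
Reagents that add atoms: none
Why: Exhaustive hydride reduction takes the lactone to the 1,4-diol without touching the three stereocentres, and the weakly nucleophilic aluminium alkoxides at low temperature disfavour silyl migration.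

Step 8
Reactants: 11 (2R,3R)-2-[(R)-[(tert-butyldimethylsilyl)oxy]{4-[(tert-butyldimethylsilyl)oxy]-3-methoxyphenyl}methyl]-3-{4-[(tert-butyldimethylsilyl)oxy]-3-methoxybenzyl}butane-1,4-diol
Product: 12 (3R,4R)-3-[(R)-[(tert-butyldimethylsilyl)oxy]{4-[(tert-butyldimethylsilyl)oxy]-3-methoxyphenyl}methyl]-4-{4-[(tert-butyldimethylsilyl)oxy]-3-methoxybenzyl}tetrahydrofuran
Conditions: PPh3, DIAD, THF, 0 °C to rt
Reagents that add atoms: none
Why: In this Mitsunobu cyclodehydration either primary hydroxyl is activated as its oxyphosphonium ion and displaced by the other in a 5-exo-tet closure, so only CH2 carbons react, no stereocentre is involved, and the silylated benzylic oxygen cannot form the isomeric ring.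

Step 9
Reactants: 12 (3R,4R)-3-[(R)-[(tert-butyldimethylsilyl)oxy]{4-[(tert-butyldimethylsilyl)oxy]-3-methoxyphenyl}methyl]-4-{4-[(tert-butyldimethylsilyl)oxy]-3-methoxybenzyl}tetrahydrofuran
Product: 13 (R)-(4-hydroxy-3-methoxyphenyl)[(3R,4R)-4-(4-hydroxy-3-methoxybenzyl)tetrahydrofuran-3-yl]methanol (target)
Conditions: Bu4NF, AcOH (1:1), THF, 0 °C to rt
Reagents that add atoms: none
Why: Fluoride-driven cleavage of all three Si–O bonds, buffered so that no free para-phenoxide can expel the benzylic oxygen, leaves the carbinol C–O bond unbroken and its configuration retained.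

## Compound list

1 | vanillin | COc1cc(C=O)ccc1O | starting material
2 | 4-[(tert-butyldimethylsilyl)oxy]-3-methoxybenzaldehyde | COc1cc(C=O)ccc1O[Si](C)(C)C(C)(C)C | intermediate
3 | {4-[(tert-butyldimethylsilyl)oxy]-3-methoxyphenyl}methanol | COc1cc(CO)ccc1O[Si](C)(C)C(C)(C)C | intermediate
4 | tert-butyl[4-(chloromethyl)-2-methoxyphenoxy]dimethylsilane | COc1cc(CCl)ccc1O[Si](C)(C)C(C)(C)C | intermediate
5 | 4-bromofuran-2(5H)-one | O=C1C=C(Br)CO1 | starting material
6 | {4-[(tert-butyldimethylsilyl)oxy]-3-methoxybenzyl}zinc chloride (not isolated) | COc1cc(C[Zn]Cl)ccc1O[Si](C)(C)C(C)(C)C | intermediate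
7 | 4-{4-[(tert-butyldimethylsilyl)oxy]-3-methoxybenzyl}furan-2(5H)-one | COc1cc(CC2=CC(=O)OC2)ccc1O[Si](C)(C)C(C)(C)C | intermediate
8 | diethoxy(methyl)silyl ether of 9 (not isolated) | COc1cc(C[C@H]2COC(=O)[C@@H]2[C@@H](O[Si](C)(OCC)OCC)c2ccc(O[Si](C)(C)C(C)(C)C)c(OC)c2)ccc1O[Si](C)(C)C(C)(C)C | intermediate
9 | (3S,4R)-3-[(R)-aryl(hydroxy)methyl]-4-benzyl lactone, 3,4-trans, anti aldol, both phenols as TBS ethers | COc1cc(C[C@H]2COC(=O)[C@@H]2[C@@H](O)c2ccc(O[Si](C)(C)C(C)(C)C)c(OC)c2)ccc1O[Si](C)(C)C(C)(C)C | intermediate
10 | TBS ether of 9 at the carbinol oxygen | COc1cc(C[C@H]2COC(=O)[C@@H]2[C@@H](O[Si](C)(C)C(C)(C)C)c2ccc(O[Si](C)(C)C(C)(C)C)c(OC)c2)ccc1O[Si](C)(C)C(C)(C)C | intermediate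
11 | (2R,3R)-butane-1,4-diol bearing the (R)-aryl(TBSO)methyl group at C-2 and the benzyl group at C-3 | COc1cc(C[C@H]([C@H](CO)[C@@H](O[Si](C)(C)C(C)(C)C)c2ccc(O[Si](C)(C)C(C)(C)C)c(OC)c2)CO)ccc1O[Si](C)(C)C(C)(C)C | intermediate
12 | tris-TBS ether of the target, (3R,4R)-oxolane with (R)-carbinol carbon | COc1cc(C[C@H]2COC[C@@H]2[C@@H](O[Si](C)(C)C(C)(C)C)c2ccc(O[Si](C)(C)C(C)(C)C)c(OC)c2)ccc1O[Si](C)(C)C(C)(C)C | intermediate
13 | (R)-(4-hydroxy-3-methoxyphenyl)[(3R,4R)-4-(4-hydroxy-3-methoxybenzyl)tetrahydrofuran-3-yl]methanol | COc1cc(C[C@H]2COC[C@@H]2[C@@H](O)c2ccc(O)c(OC)c2)ccc1O | target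

## Step count and risks

Total steps: 9
Longest linear sequence: 9 steps (1 to 13; aldehyde 2 is used twice)

**Risk 1 (step 5).**
- What may go wrong: hydrosilylation of the aldehyde, or silylation of the rhodium enolate, may outrun C–C bond formation. Catalyst and substrate control may also diverge, giving poor facial selectivity.
- Fallback: known chemistry in two stages, setting out from 7.
- Asymmetric conjugate reduction with a ligated copper hydride should give (R)-4-{4-[(tert-butyldimethylsilyl)oxy]-3-methoxybenzyl}dihydrofuran-2(3H)-one F1. Conditions are Cu(OAc)2·H2O, the p-tol-BINAP enantiomer that serves the Si face of C-4, polymethylhydrosiloxane, t-BuOH and toluene.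
- Soft enolisation with Bu2BOTf and i-Pr2NEt (CH2Cl2, −78 °C) gives the dibutylboron enolate of the (R)-lactone F2.
- F2 adds to 2 through a tight closed chair, anti to the benzyl group, to give the dibutylboron aldolate F3.
- Hydrolysis with pH 7 buffer and MeOH comes back to the route at 9.

**Risk 2 (step 4).**
- What may go wrong: Wurtz-type homocoupling during zinc insertion into the electron-rich benzylic chloride, or decomposition of the bromobutenolide during coupling.
- Fallback: the polarity of the two partners is inverted, so that no benzylic organometallic is needed. It sets out from 5.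
- Stannylation with (Bu3Sn)2 and Pd(PPh3)4 in hot toluene gives 4-(tributylstannyl)furan-2(5H)-one F4.
- Stille coupling of F4 with chloride 4 as the electrophile (Pd2(dba)3, AsPh3, THF) comes back to the route at 7.

**Risk 3 (step 7).**
- What may go wrong: the silyl group may migrate from the benzylic oxygen to the newly formed neighbouring primary alkoxide. This would unmask the benzylic oxygen and divert the later ring closure.
- Fallback: the ring is never opened. It sets out from 10.
- Partial reduction with i-Bu2AlH (1.1 equiv, toluene, −78 °C) gives (3S,4R)-4-{4-[(tert-butyldimethylsilyl)oxy]-3-methoxybenzyl}-3-[(R)-[(tert-butyldimethylsilyl)oxy]{4-[(tert-butyldimethylsilyl)oxy]-3-methoxyphenyl}methyl]tetrahydrofuran-2-ol F5.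
- Ionic reduction of the derived oxocarbenium ion (Et3SiH, BF3·OEt2, CH2Cl2, −78 °C) comes back to the route at 12, bypassing 11 and step 8.

Further compounds
F1 | step 5 | (R)-4-{4-[(tert-butyldimethylsilyl)oxy]-3-methoxybenzyl}dihydrofuran-2(3H)-one | COc1cc(C[C@H]2COC(=O)C2)ccc1O[Si](C)(C)C(C)(C)C
F2 | step 5 | dibutylboron enolate of the (R)-lactone | COc1cc(C[C@H]2COC(OB(CCCC)CCCC)=C2)ccc1O[Si](C)(C)C(C)(C)C
F3 | step 5 | dibutylboron aldolate | COc1cc(C[C@H]2COC(=O)[C@@H]2[C@@H](OB(CCCC)CCCC)c2ccc(O[Si](C)(C)C(C)(C)C)c(OC)c2)ccc1O[Si](C)(C)C(C)(C)C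
F4 | step 4 | 4-(tributylstannyl)furan-2(5H)-one | CCCC[Sn](CCCC)(CCCC)C1=CC(=O)OC1
F5 | step 7 | (3S,4R)-4-{4-[(tert-butyldimethylsilyl)oxy]-3-methoxybenzyl}-3-[(R)-[(tert-butyldimethylsilyl)oxy]{4-[(tert-butyldimethylsilyl)oxy]-3-methoxyphenyl}methyl]tetrahydrofuran-2-ol | COc1cc(C[C@H]2COC(O)[C@@H]2[C@@H](O[Si](C)(C)C(C)(C)C)c2ccc(O[Si](C)(C)C(C)(C)C)c(OC)c2)ccc1O[Si](C)(C)C(C)(C)C
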